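Readings and results were computed with constants of no real substance; scatter was added.

The leftover comes first: at 8.00 d the south-east run still holds 25.5% E and the west run 25.2%. Both stay near that up to 20.0 d, so in both runs the most E read lies in the early hump.

| flask | Q | remark | time |
|---|---|---|---|
| south-east | 0.35 M | run made earlier |  |
| west | 0.55 M | run made earlier |  |
| flask | 0.25 M |  | 15 d |

| run | time / d | E / % |
|---|---|---|
| south-east | 0.167 | 33.6 |
| south-east | 0.417 | 39.7 |
| south-east | 0.833 | 33.9 |
| south-east | 1.67 | 25.8 |
| south-east | 4.00 | 25.3 |
| south-east | 8.00 | 25.5 |
| south-east | 20.0 | 26.1 |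
| west | 0.167 | 30.6 |
| west | 0.417 | 38.0 |
| west | 0.833 | 36.2 |
| west | 1.67 | 26.2 |
| west | 4.00 | 25.8 |
| west | 8.00 | 25.2 |
| west | 20.0 | 26.7 |

(scatter of a reading: 0.5 percentage points)

- when, up to 15 d, the flask holds most E
- the amount of E, in percent of the Q charged, at that time

- the analysis behind the earlier runs scatters by 0.5 percentage points, standard deviation
- a reading or a percentage of E counts all its forms, free or not

In the first instants E climbs: at 0.167 d the south-east run shows 33.6%, and the richer west run shows less, 30.6%. Both readings belong to one time, so their ratio, 1.10, is a ratio of mean net rates, in percent of the charge, from which time has dropped out. Suppose that, at one time, the percentage gained goes inversely as the starting [Q] plus a constant concentration. That constant, the charge scale 1.69 M, is then read from the two runs, and it is a rough reading that carries their scatter. In the middle, the top south-east reading is 39.7% at 0.417 d. After that reading E falls in both runs until the plateau.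

For the flask, with [Q] at 0.25 M, the charge scale lifts that top reading to 41.7%. For the time, this reckoning simply keeps that reading's 0.417 d. The forecast says 41% (38.5% to 44%) at 0.33 d (0.22 d to 0.45 d), earlier than this reckoning, on the ground that “Peak time therefore scales roughly as concentration to the 0.6 power”.

The flask gives 43.3% at 0.410 d, later than the forecast's time. At that moment it also holds Q 16.0%, X 21.5% and D 19.2%. The charge scale's 41.7% lies 1.6 percentage points below the result.

    Q → E (k = 0.00250 min⁻¹)
    2 Q ⇌ X (K = 15.0 M⁻¹, k = 0.00350 M⁻¹ min⁻¹)
    E ⇌ D (K = 2.80, k = 0.00110 min⁻¹)
    J ⇌ E, rate k4*(cs4 - [E]) while solid is left; crystals form when [E] > cs4 (solubility = 0.150 M, k = 0.230 min⁻¹)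

For the neighbour flask charged with 0.42 M of Q, the charge scale gives 38.4%. The computed best there is 39.1%.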